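**Plan**

1. The last disconnection removes the silyl group from O7. Ring A is then opened at four bonds (C4a–C5, C5–C6, C7–C8, C8–C8a), leaving a 4-pyranone (ring C) that carries a diazoacetyl group, and a silyloxyacetylene.
2. This works because ring A (C4a, C5, C6, C7, C8, C8a) is a benzene ring fused to ring C along C4a–C8a, with a hydroxyl at C5 beside the fusion atom C4a and a second oxygen at C7. That is the 1,3-dioxygen pattern obtained when a vinylketene (here the pyranone C8a=C4a bond plus a ketene) combines with an oxygen-substituted alkyne.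
3. The pyranone is cut further at C2–C1' (bond to ring B) and traced to kojic acid, whose CH2OH carbon becomes C5. C8 comes from diazomethane, C6 and C7 from the alkyne.
4. Forward: ring C is bought as kojic acid, ring B is attached by cross-coupling with its prenyl ether already in place, the side chain is raised to the diazo ketone, ring A is annulated last, and O7 is desilylated.
5. The target has no stereocentre and its only non-ring double bond carries two identical methyl groups, so no stereochemistry has to be set.

Key step: step 9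

Remark: the arylboron building block is used as its commercial pinacol ester, so that the phenol can be alkylated cleanly before the coupling.

**Route**

Step 1
Reactants: 1 4-(4,4,5,5-tetramethyl-1,3,2-dioxaborolan-2-yl)phenol; 2 1-bromo-3-methylbut-2-ene (prenyl bromide)
Product: 3 4,4,5,5-tetramethyl-2-[4-(3-methylbut-2-enyloxy)phenyl]-1,3,2-dioxaborolane
Conditions: K2CO3, acetone, 50 °C
Reagents that add atoms: none
Why: Williamson ether synthesis, in which the phenoxide displaces the primary allylic bromide at its unhindered CH2 carbon (SN2) while the pinacol boronate is inert to carbonate in a dry aprotic solvent.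

Step 2
Reactants: 4 kojic acid (5-hydroxy-2-(hydroxymethyl)-4H-pyran-4-one)
Product: 5 6-bromo-5-hydroxy-2-(hydroxymethyl)-4H-pyran-4-one
Conditions: NBS, MeCN/H2O, 0 °C to rt
Reagents that add atoms: N-bromosuccinimide, O=C1CCC(=O)N1Br
Why: Electrophilic bromination of the enolic 3-hydroxy-4-pyranone, which should go to C6, the ring carbon next to the free hydroxyl and the usual site of electrophilic substitution in kojic acid.

Step 3
Reactants: 5 6-bromo-5-hydroxy-2-(hydroxymethyl)-4H-pyran-4-one
Product: 6 6-bromo-2-(hydroxymethyl)-5-methoxy-4H-pyran-4-one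
Conditions: MeI, K2CO3, DMF, rt
Reagents that add atoms: iodomethane, CI
Why: Chemoselective Williamson O-methylation, since carbonate deprotonates only the acidic enolic hydroxyl and leaves the primary alcohol un-ionized and unalkylated.

Step 4
Reactants: 6 6-bromo-2-(hydroxymethyl)-5-methoxy-4H-pyran-4-one; 3 4,4,5,5-tetramethyl-2-[4-(3-methylbut-2-enyloxy)phenyl]-1,3,2-dioxaborolane
Product: 7 2-(hydroxymethyl)-5-methoxy-6-[4-(3-methylbut-2-enyloxy)phenyl]-4H-pyran-4-one
Conditions: PdCl2(dppf) (5 mol %; dppf = 1,1'-bis(diphenylphosphino)ferrocene), K2CO3, 1,4-dioxane/H2O (4:1), 80 °C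
Reagents that add atoms: none
Why: Suzuki–Miyaura coupling of a vinylogous acyl bromide, where oxidative addition to the β-bromo enone is fast, the free alcohol is tolerated, and the trisubstituted prenyl ether ionizes too slowly at zerovalent palladium to compete.

Step 5
Reactants: 7 2-(hydroxymethyl)-5-methoxy-6-[4-(3-methylbut-2-enyloxy)phenyl]-4H-pyran-4-one
Product: 9 5-methoxy-6-[4-(3-methylbut-2-enyloxy)phenyl]-4-oxo-4H-pyran-2-carboxylic acid, via pyranone-2-carbaldehyde 8 (not isolated)
Conditions: TEMPO (2,2,6,6-tetramethylpiperidin-1-oxyl, 20 mol %), PhI(OAc)2 (2.2 equiv), MeCN/H2O (1:1), rt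
Reagents that add atoms: water, O
Why: Oxoammonium-mediated (TEMPO/PhI(OAc)2) oxidation of the primary alcohol through the aldehyde and its hydrate to the acid, which avoids strongly acidic chromium reagents and should leave the prenyl alkene and the aryl ethers untouched.

Step 6
Reactants: 9 5-methoxy-6-[4-(3-methylbut-2-enyloxy)phenyl]-4-oxo-4H-pyran-2-carboxylic acid
Product: 11 2-(diazoacetyl)-5-methoxy-6-[4-(3-methylbut-2-enyloxy)phenyl]-4H-pyran-4-one, via isobutyl carbonic anhydride 10 (not isolated)
Conditions: i-BuOCOCl, N-methylmorpholine, THF, −15 °C; then CH2N2 (Et2O, 3 equiv), −15 °C to rt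
Reagents that add atoms: diazomethane, C=[N+]=[N-]; isobutyl chloroformate, CC(C)COC(Cl)=O (its atoms stay only in intermediate 10)
Why: Acylation of diazomethane by a mixed carbonic anhydride (the diazo ketone stage of an Arndt–Eistert sequence), an activation that generates no free HCl and so spares the acid-sensitive prenyl ether.

Step 7
Reactants: 12 ethynyltrimethylsilane; 13 triisopropylsilyl trifluoromethanesulfonate
Product: 16 triisopropyl{[(trimethylsilyl)ethynyl]oxy}silane, via lithium (trimethylsilyl)acetylide 14 (not isolated), via lithium 2-(trimethylsilyl)ethynolate 15 (not isolated)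
Conditions: LiN(SiMe3)2 (2.1 equiv), THF, −78 °C; t-BuOOH (1.0 equiv, decane), −78 to 0 °C; then 13, −78 to 0 °C
Reagents that add atoms: tert-butyl hydroperoxide, CC(C)(C)OO; lithium bis(trimethylsilyl)amide, [Li]N([Si](C)(C)C)[Si](C)(C)C (lithium stays only in intermediates 14 and 15)
Why: Oxidation of a lithium acetylide by lithium tert-butyl peroxide (attack of the carbanion on the O–O bond) should give ynolate 15, which the bulky, hard silyl triflate caps on oxygen and not on the SiMe3-bearing carbon, as is usual when triisopropylsilyl ynol ethers are made from ynolates.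

Step 8
Reactants: 16 triisopropyl{[(trimethylsilyl)ethynyl]oxy}silane
Product: 17 (ethynyloxy)triisopropylsilane
Conditions: K2CO3 (0.1 equiv), MeOH/THF, 0 °C, short contact; pentane extraction, bulb-to-bulb distillation, stored cold
Reagents that add atoms: none
Why: Base-catalysed methanolysis of an alkynyl–SiMe3 bond (protodesilylation), in which methoxide should attack the small SiMe3 group far faster than the hindered i-Pr3Si–O group, while the electron-rich alkyne does not add methanol without acid.

Step 9
Reactants: 11 2-(diazoacetyl)-5-methoxy-6-[4-(3-methylbut-2-enyloxy)phenyl]-4H-pyran-4-one; 17 (ethynyloxy)triisopropylsilane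
Product: 22 5-hydroxy-3-methoxy-2-[4-(3-methylbut-2-enyloxy)phenyl]-7-(triisopropylsilyloxy)-4H-chromen-4-one, via pyranonyl ketene 18 (not isolated), via 3-silyloxycyclobutenone 19 (not isolated), via dienylketene 20 (not isolated), via 4aH-dienone 21 (not isolated)
Conditions: 17 (2.5 equiv), ClCH2CH2Cl (0.05 M, degassed, Ar), hν (420–440 nm LEDs), rt; then 80 °C in the dark
Reagents that add atoms: none
Why: Light absorbed in the n–π* band of the diazo ketone expels N2 and the pyranonyl group shifts to the former diazo carbon (Wolff rearrangement, bond C8–C8a), giving ketene 18, which is attacked at its central carbon by the unsubstituted, nucleophilic carbon of 17 so that the [2+2] adduct is cyclobutenone 19 (bonds C5–C6 and C7–C8). Warming then opens 19 by a 4π electrocyclic reaction to dienylketene 20, whose ketene carbon bonds to pyranone C3 in a thermal disrotatory 6π electrocyclization (bond C4a–C5, the closure of ring A) to give dienone 21, and enolization delivers the hydrogen-bonded C5 phenol of 22. The closest known chemistry is the Danheiser benzannulation in its diazo ketone form, established for silyloxyalkynes with aryl, heteroaryl and cycloalkenyl diazomethyl ketones; here the pyranone C2=C3 bond plays the part of the alkene of a cycloalkenyl ketene. No stereocentre survives, since the only sp3 centre formed (C4a in 21) is erased on tautomerization. Two selectivities are required: the orientation of the [2+2] step, secured by the donor oxygen of 17, which makes the CH terminus the nucleophile (silyloxy carbon becomes C7, ketene carbonyl carbon becomes C5), and the site of ring closure, unambiguous because pyranone C2 has only one carbon neighbour, C3. Violet-blue light is chosen because the aryl pyranone, the prenyl aryl ether and the chelated product should absorb little there, and the chelated 5-OH of 22 is too weak a nucleophile to intercept the ketenes.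

Step 10
Reactants: 22 5-hydroxy-3-methoxy-2-[4-(3-methylbut-2-enyloxy)phenyl]-7-(triisopropylsilyloxy)-4H-chromen-4-one
Product: 23 5,7-dihydroxy-3-methoxy-2-[4-(3-methylbut-2-enyloxy)phenyl]-4H-chromen-4-one (5,7-dihydroxy-3-methoxy-4'-prenyloxyflavone)
Conditions: Bu4NF (1.1 equiv), AcOH (1.2 equiv), THF, 0 °C
Reagents that add atoms: none
Why: Fluoride-induced cleavage of an aryl silyl ether, fast for the acidic 7-phenol of a flavone, with acetic acid keeping the medium near neutral and the methyl and prenyl ethers inert to fluoride.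

**Compound list**

1 | 4-(4,4,5,5-tetramethyl-1,3,2-dioxaborolan-2-yl)phenol | CC1(C)OB(c2ccc(O)cc2)OC1(C)C | starting material
2 | 1-bromo-3-methylbut-2-ene (prenyl bromide) | CC(C)=CCBr | starting material
3 | 4,4,5,5-tetramethyl-2-[4-(3-methylbut-2-enyloxy)phenyl]-1,3,2-dioxaborolane | CC(C)=CCOc1ccc(cc1)B1OC(C)(C)C(C)(C)O1 | intermediate
4 | kojic acid, 5-hydroxy-2-(hydroxymethyl)-4H-pyran-4-one | O=c1cc(CO)occ1O | starting material
5 | 6-bromo-5-hydroxy-2-(hydroxymethyl)-4H-pyran-4-one | O=c1cc(CO)oc(Br)c1O | intermediate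
6 | 6-bromo-2-(hydroxymethyl)-5-methoxy-4H-pyran-4-one | COc1c(Br)oc(CO)cc1=O | intermediate
7 | 2-(hydroxymethyl)-5-methoxy-6-[4-(3-methylbut-2-enyloxy)phenyl]-4H-pyran-4-one | COc1c(-c2ccc(OCC=C(C)C)cc2)oc(CO)cc1=O | intermediate
8 | 5-methoxy-6-[4-(3-methylbut-2-enyloxy)phenyl]-4-oxo-4H-pyran-2-carbaldehyde | COc1c(-c2ccc(OCC=C(C)C)cc2)oc(C=O)cc1=O | intermediate
9 | 5-methoxy-6-[4-(3-methylbut-2-enyloxy)phenyl]-4-oxo-4H-pyran-2-carboxylic acid | COc1c(-c2ccc(OCC=C(C)C)cc2)oc(C(=O)O)cc1=O | intermediate
10 | isobutyl carbonic 5-methoxy-6-[4-(3-methylbut-2-enyloxy)phenyl]-4-oxo-4H-pyran-2-carboxylic anhydride | COc1c(-c2ccc(OCC=C(C)C)cc2)oc(C(=O)OC(=O)OCC(C)C)cc1=O | intermediate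
11 | 2-(diazoacetyl)-5-methoxy-6-[4-(3-methylbut-2-enyloxy)phenyl]-4H-pyran-4-one | COc1c(-c2ccc(OCC=C(C)C)cc2)oc(C(=O)C=[N+]=[N-])cc1=O | intermediate
12 | ethynyltrimethylsilane | C#C[Si](C)(C)C | starting material
13 | triisopropylsilyl trifluoromethanesulfonate | CC(C)[Si](OS(=O)(=O)C(F)(F)F)(C(C)C)C(C)C | starting material
14 | lithium (trimethylsilyl)acetylide | [Li]C#C[Si](C)(C)C | intermediate
15 | lithium 2-(trimethylsilyl)ethynolate | [Li]OC#C[Si](C)(C)C | intermediate
16 | triisopropyl{[(trimethylsilyl)ethynyl]oxy}silane | CC(C)[Si](OC#C[Si](C)(C)C)(C(C)C)C(C)C | intermediate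
17 | (ethynyloxy)triisopropylsilane | C#CO[Si](C(C)C)(C(C)C)C(C)C | intermediate
18 | 5-methoxy-6-[4-(3-methylbut-2-enyloxy)phenyl]-2-(2-oxoethenyl)-4H-pyran-4-one (ketene) | COc1c(-c2ccc(OCC=C(C)C)cc2)oc(C=C=O)cc1=O | intermediate
19 | 5-methoxy-6-[4-(3-methylbut-2-enyloxy)phenyl]-2-[4-oxo-2-(triisopropylsilyloxy)cyclobut-2-en-1-yl]-4H-pyran-4-one (racemic) | COc1c(-c2ccc(OCC=C(C)C)cc2)oc(C2C(=O)C=C2O[Si](C(C)C)(C(C)C)C(C)C)cc1=O | intermediate
20 | 5-methoxy-6-[4-(3-methylbut-2-enyloxy)phenyl]-2-[(1E)-4-oxo-2-(triisopropylsilyloxy)buta-1,3-dien-1-yl]-4H-pyran-4-one (dienylketene) | COc1c(-c2ccc(OCC=C(C)C)cc2)oc(/C=C(\C=C=O)O[Si](C(C)C)(C(C)C)C(C)C)cc1=O | intermediate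
21 | 3-methoxy-2-[4-(3-methylbut-2-enyloxy)phenyl]-7-(triisopropylsilyloxy)-4aH-chromene-4,5-dione (racemic) | COC1=C(c2ccc(OCC=C(C)C)cc2)OC2=CC(O[Si](C(C)C)(C(C)C)C(C)C)=CC(=O)C2C1=O | intermediate
22 | 5-hydroxy-3-methoxy-2-[4-(3-methylbut-2-enyloxy)phenyl]-7-(triisopropylsilyloxy)-4H-chromen-4-one | COc1c(-c2ccc(OCC=C(C)C)cc2)oc2cc(O[Si](C(C)C)(C(C)C)C(C)C)cc(O)c2c1=O | intermediate
23 | 5,7-dihydroxy-3-methoxy-2-[4-(3-methylbut-2-enyloxy)phenyl]-4H-chromen-4-one | COc1c(-c2ccc(OCC=C(C)C)cc2)oc2cc(O)cc(O)c2c1=O | target

**Step count**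

Total: 10 steps. Longest linear sequence: 7 steps (kojic acid 4 to target 23 through steps 2, 3, 4, 5, 6, 9 and 10).

**Steps most likely to fail**

First, step 9. The aryl pyranone chromophore may compete for light and rearrange, the [2+2] capture of the ketene may be too slow so that the ketene dimerizes or is hydrolysed, or the cyclobutenone may open sluggishly. The fallback generates the same ketene without light and sets out from diazo ketone 11. Wolff rearrangement catalysed by PhCO2Ag with Et3N in aqueous dioxane should give the homologous acid [5-methoxy-6-[4-(3-methylbut-2-enyloxy)phenyl]-4-oxo-4H-pyran-2-yl]acetic acid F1. This is converted under neutral conditions with 1-chloro-N,N,2-trimethylprop-1-en-1-amine into [5-methoxy-6-[4-(3-methylbut-2-enyloxy)phenyl]-4-oxo-4H-pyran-2-yl]acetyl chloride F2. Slow addition of F2 to Et3N and alkyne 17 in CH2Cl2 in the dark should form ketene 18 by dehydrochlorination and then cyclobutenone 19. Heating in toluene at 80–110 °C should carry 19 through the electrocyclic sequence, and the route is rejoined at 22.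

Second, step 8. Methanolysis may also strip the oxygen-bound silyl group (the ynolate is a good leaving group), and the volatile terminal alkyne may be lost on isolation. The fallback omits the alkyne desilylation and sets out from 16 and diazo ketone 11. Under the conditions of step 9 the disubstituted silyloxyalkyne should react with the same orientation, now placing SiMe3 on C6, to give 5-hydroxy-3-methoxy-2-[4-(3-methylbut-2-enyloxy)phenyl]-7-(triisopropylsilyloxy)-6-(trimethylsilyl)-4H-chromen-4-one F3. Treatment with Bu4NF and AcOH in wet THF should remove the O7 silyl group and then the C6 silane by ipso-protonation of the phloroglucinol-type ring (an α-silyl ketone in its keto form). The route is rejoined at target 23.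

Third, step 6. Diazomethane may add as a 1,3-dipole across the doubly activated C2=C3 bond of the pyranone, or attack the carbonate carbonyl of the mixed anhydride. The fallback avoids acylation of diazomethane and sets out from alcohol 7. MnO2 in CH2Cl2 should stop at aldehyde 8, now isolated. MeMgBr at −78 °C should add to the aldehyde in preference to the vinylogous ester carbonyl and give racemic 2-(1-hydroxyethyl)-5-methoxy-6-[4-(3-methylbut-2-enyloxy)phenyl]-4H-pyran-4-one F4. Dess–Martin periodinane should give 2-acetyl-5-methoxy-6-[4-(3-methylbut-2-enyloxy)phenyl]-4H-pyran-4-one F5. Its lithium enolate (LiN(SiMe3)2, THF, −78 °C) is trifluoroacetylated with CF3CO2CH2CF3 to 4,4,4-trifluoro-1-{5-methoxy-6-[4-(3-methylbut-2-enyloxy)phenyl]-4-oxo-4H-pyran-2-yl}butane-1,3-dione F6. Detrifluoroacetylative diazo transfer with MsN3, Et3N and water in MeCN should then give the diazo ketone, and the route is rejoined at 11.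

**Further compounds**

F1 | step 9 | [5-methoxy-6-[4-(3-methylbut-2-enyloxy)phenyl]-4-oxo-4H-pyran-2-yl]acetic acid | COc1c(-c2ccc(OCC=C(C)C)cc2)oc(CC(=O)O)cc1=O
F2 | step 9 | [5-methoxy-6-[4-(3-methylbut-2-enyloxy)phenyl]-4-oxo-4H-pyran-2-yl]acetyl chloride | COc1c(-c2ccc(OCC=C(C)C)cc2)oc(CC(=O)Cl)cc1=O
F3 | step 8 | 5-hydroxy-3-methoxy-2-[4-(3-methylbut-2-enyloxy)phenyl]-7-(triisopropylsilyloxy)-6-(trimethylsilyl)-4H-chromen-4-one | COc1c(-c2ccc(OCC=C(C)C)cc2)oc2cc(O[Si](C(C)C)(C(C)C)C(C)C)c([Si](C)(C)C)c(O)c2c1=O
F4 | step 6 | 2-(1-hydroxyethyl)-5-methoxy-6-[4-(3-methylbut-2-enyloxy)phenyl]-4H-pyran-4-one (racemic) | COc1c(-c2ccc(OCC=C(C)C)cc2)oc(C(C)O)cc1=O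
F5 | step 6 | 2-acetyl-5-methoxy-6-[4-(3-methylbut-2-enyloxy)phenyl]-4H-pyran-4-one | COc1c(-c2ccc(OCC=C(C)C)cc2)oc(C(C)=O)cc1=O
F6 | step 6 | 4,4,4-trifluoro-1-{5-methoxy-6-[4-(3-methylbut-2-enyloxy)phenyl]-4-oxo-4H-pyran-2-yl}butane-1,3-dione | COc1c(-c2ccc(OCC=C(C)C)cc2)oc(C(=O)CC(=O)C(F)(F)F)cc1=O
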